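**Retrosynthetic overview**

1. Last bond (C–O): the ester between the primary alcohol of 4'-oxomacrophorin A and one of the two enantiotopic carbonyls of 3-hydroxy-3-methylglutaric anhydride. The ring-opening sets C3' and frees the acid, so no protecting group is needed.
2. Oxirane (two C–O bonds): hydroxyl-directed, tartrate-controlled nucleophilic epoxidation of a quinone 4-monoketal (site and face), then ketal hydrolysis.
3. C11–C2' bond: Negishi coupling of albicanylzinc iodide with a 2-bromoquinone monoketal, itself made by oxidative dearomatisation (C–O) of a bromophenol.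
4. Albicanyl iodide: (+)-sclareolide → lactol → alkoxy-radical excision of C12 → 11-iodo-8α-ol → exocyclic alkene.
5. Ring order: decalin (rings A and B) from the chiral pool, the six-membered oxygenated ring from the arene, the oxirane last.

Notation: "albicanyl" is the [(1S,4aS,8aS)-5,5,8a-trimethyl-2-methylidenedecahydronaphthalen-1-yl]methyl group (drim-8(12)-en-11-yl). Drimane numbering (C8, C9, C11, C12) is used for the decalin.

Assumption: the bromophenol and the anhydride are bought as such. The sense of induction of each chiral controller of the epoxidation (diisopropyl L-tartrate, the diol of one fallback) is taken as written, and its antipode is used if a first run shows the opposite sense. The pseudo-enantiomer of the cinchona sulfonamide is chosen, from a first run, to deliver 13.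

**Route**

Step 1
Reactants: 1 (+)-sclareolide
Product: 2 sclareolide lactol, (3aR,5aS,9aS,9bR)-3a,6,6,9a-tetramethyldodecahydronaphtho[2,1-b]furan-2-ol (anomer mixture)
Conditions: i-Bu2AlH (1.1 equiv), CH2Cl2, −78 °C; aqueous work-up
Reagents that add atoms: none
Why: Lactone-to-lactol reduction with i-Bu2AlH stops at the tetrahedral aluminium hemiacetal at −78 °C; the four ring stereocentres are untouched and the anomeric mixture is of no consequence.

Step 2
Reactants: 2 sclareolide lactol
Product: 3 (1R,2R,4aS,8aS)-1-(iodomethyl)-2,5,5,8a-tetramethyldecahydronaphthalen-2-yl formate (11-iododriman-8α-yl formate)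
Conditions: PhI(OAc)2 (1.2 equiv), I2 (1.0 equiv), CH2Cl2, visible light, 25 °C
Reagents that add atoms: iodine (SMILES: II)
Why: Suárez alkoxy-radical fragmentation: the lactol hypoiodite homolyses, β-scission of the C11–C12 bond leaves C12 as the 8α-formate and gives a primary C11 radical that is trapped by iodine, so C8 and C9 keep their configuration.

Step 3
Reactants: 3 11-iododriman-8α-yl formate
Product: 4 (1R,2R,4aS,8aS)-1-(iodomethyl)-2,5,5,8a-tetramethyldecahydronaphthalen-2-ol (11-iododriman-8α-ol)
Conditions: K2CO3 (0.2 equiv), MeOH, 0 °C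
Reagents that add atoms: none
Why: Base-catalysed transesterification (methanolysis) of a formate, the most labile carboxylic ester, frees the tertiary 8α-alcohol under conditions too mild for oxetane closure onto the hindered C11 iodide.

Step 4
Reactants: 4 11-iododriman-8α-ol
Product: 5 albicanyl iodide, (1S,4aS,8aS)-1-(iodomethyl)-5,5,8a-trimethyl-2-methylidenedecahydronaphthalene
Conditions: SOCl2 (1.5 equiv), Et3N (4 equiv), CH2Cl2, −78 °C
Reagents that add atoms: none
Why: E2-type dehydration through the chlorosulfite: the equatorial 8α-O leaving group has no anti-periplanar ring hydrogen, so a C12 methyl hydrogen is removed and the exocyclic 8(12)-alkene dominates (minor ring-alkene isomers are removed on AgNO3-impregnated SiO2); C9 is not epimerised.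

Step 5
Reactants: 6 (4-bromo-3-hydroxyphenyl)methanol
Product: 7 2-bromo-5-(hydroxymethyl)-4,4-dimethoxycyclohexa-2,5-dien-1-one
Conditions: PhI(OAc)2 (2.2 equiv), MeOH, 0 → 25 °C
Reagents that add atoms: methanol (SMILES: CO)
Why: Oxidative dearomatisation of a para-unsubstituted phenol by trivalent iodine: para-methoxylation and a second oxidation give the quinone monoketal, with the ketal carbon para to the former OH and therefore next to the CH2OH-bearing carbon, which fixes which carbonyl is masked.

Step 6
Reactants: 5 albicanyl iodide; 7 2-bromo-5-(hydroxymethyl)-4,4-dimethoxycyclohexa-2,5-dien-1-one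
Product: 9 2-albicanyl-5-(hydroxymethyl)-4,4-dimethoxycyclohexa-2,5-dien-1-one, via albicanylzinc iodide 8 (not isolated)
Conditions: 5, Zn dust (2 equiv), LiCl (1.5 equiv), THF, 40 °C; solution decanted from Zn and added slowly to 7 (1.2 equiv), Pd(OAc)2 (3 mol%), SPhos (6 mol%), THF, 25 °C
Reagents that add atoms: none
Why: Negishi coupling: LiCl-assisted zinc insertion into the primary iodide, oxidative addition of zerovalent palladium into the C–Br bond of the α-bromoenone, and SPhos-accelerated reductive elimination that outruns β-hydride elimination and protonolysis by the free OH; no stereocentre is formed or touched.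

Step 7
Reactants: 9 2-albicanyl-5-(hydroxymethyl)-4,4-dimethoxycyclohexa-2,5-dien-1-one
Product: 10 (1R,6S)-1-albicanyl-4-(hydroxymethyl)-5,5-dimethoxy-7-oxabicyclo[4.1.0]hept-3-en-2-one
Conditions: Ph3COOH (2.5 equiv), NaN(SiMe3)2 (2.2 equiv), diisopropyl L-tartrate (1.2 equiv), 4 Å MS, PhMe, −40 °C
Reagents that add atoms: trityl hydroperoxide (SMILES: OOC(c1ccccc1)(c1ccccc1)c1ccccc1)
Why: Tartrate-mediated, hydroxyl-directed nucleophilic (Weitz–Scheffer) epoxidation: only the C2=C3 enone bond has an unsubstituted β-carbon, the deprotonated C5 hydroxymethyl group holds the Na+/tartrate/Ph3COO− assembly next to C3 across the ketal carbon, and the tartrate decides the face, so both oxirane centres (1R,6S) are set together by reagent control with the remote decalin playing no part.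

Step 8
Reactants: 10 epoxy ketal
Product: 11 4'-oxomacrophorin A, (1R,6S)-1-albicanyl-4-(hydroxymethyl)-7-oxabicyclo[4.1.0]hept-3-ene-2,5-dione
Conditions: TsOH·H2O (0.2 equiv), acetone/H2O (10:1), 25 °C
Reagents that add atoms: water (SMILES: O)
Why: Acid-catalysed hydrolysis of the dimethyl ketal; the oxirane flanked by carbonyl and ketal carbons resists acid opening and the 1,1-disubstituted alkene is not protonated by dilute sulfonic acid at 25 °C, so both oxirane centres survive.

Step 9
Reactants: 11 4'-oxomacrophorin A; 12 3-hydroxy-3-methylglutaric anhydride (4-hydroxy-4-methyloxane-2,6-dione)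
Product: 13 4'-oxomacrophorin D, the (3S)-3-hydroxy-3-methylglutaric acid monoester of 11 at its primary alcohol
Conditions: 12 (1.3 equiv), 9-amino-9-deoxy-epi-quinidine or -epi-quinine N-[3,5-bis(trifluoromethyl)benzenesulfonyl] amide (15 mol%, pseudo-enantiomer as required for the 3'S ester), MTBE/THF (4:1), −20 °C
Reagents that add atoms: none
Why: Proposed new method: catalyst-controlled choice between the enantiotopic carbonyls of an anhydride whose prochiral carbon is quaternary and carries a free OH, with a complex alcohol as the limiting partner; the sulfonamide N–H hydrogen-bonds to the reacting C=O, the quinuclidine nitrogen acts as general base on the CH2OH of 11, and the tertiary OH of 12 donates a further hydrogen bond to a sulfonyl oxygen, which tells OH from CH3 and exposes only the pro-S acyl group, so one ring-opening forms the ester C–O bond, sets C3' (S) and frees the acid; the closest known reaction type is the cinchona-sulfonamide or cinchona-thiourea catalysed alcoholysis (methanol, benzyl or allyl alcohol) of meso and 3-monosubstituted glutaric anhydrides.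

**Compound list**

1 | (+)-sclareolide, (3aR,5aS,9aS,9bR)-3a,6,6,9a-tetramethyldecahydronaphtho[2,1-b]furan-2(1H)-one | C[C@]12CCCC([C@@H]1CC[C@@]3([C@@H]2CC(=O)O3)C)(C)C | starting material
2 | sclareolide lactol (anomer mixture) | C[C@]12CCCC([C@@H]1CC[C@@]3([C@@H]2CC(O)O3)C)(C)C | intermediate
3 | (1R,2R,4aS,8aS)-1-(iodomethyl)-2,5,5,8a-tetramethyldecahydronaphthalen-2-yl formate | C[C@]12CCCC([C@@H]1CC[C@@]([C@@H]2CI)(C)OC=O)(C)C | intermediate
4 | (1R,2R,4aS,8aS)-1-(iodomethyl)-2,5,5,8a-tetramethyldecahydronaphthalen-2-ol | C[C@]12CCCC([C@@H]1CC[C@@]([C@@H]2CI)(C)O)(C)C | intermediate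
5 | albicanyl iodide, (1S,4aS,8aS)-1-(iodomethyl)-5,5,8a-trimethyl-2-methylidenedecahydronaphthalene | C=C1CC[C@H]2C(C)(C)CCC[C@]2(C)[C@H]1CI | intermediate
6 | (4-bromo-3-hydroxyphenyl)methanol | OCc1ccc(Br)c(O)c1 | starting material
7 | 2-bromo-5-(hydroxymethyl)-4,4-dimethoxycyclohexa-2,5-dien-1-one | COC1(OC)C=C(Br)C(=O)C=C1CO | intermediate
8 | albicanylzinc iodide (LiCl-complexed, THF solution) | C=C1CC[C@H]2C(C)(C)CCC[C@]2(C)[C@H]1C[Zn]I | intermediate
9 | 2-albicanyl-5-(hydroxymethyl)-4,4-dimethoxycyclohexa-2,5-dien-1-one | C=C1CC[C@H]2C(C)(C)CCC[C@]2(C)[C@H]1CC1=CC(OC)(OC)C(CO)=CC1=O | intermediate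
10 | (1R,6S)-1-albicanyl-4-(hydroxymethyl)-5,5-dimethoxy-7-oxabicyclo[4.1.0]hept-3-en-2-one | C=C1CC[C@H]2C(C)(C)CCC[C@]2(C)[C@H]1C[C@@]12O[C@@H]1C(OC)(OC)C(CO)=CC2=O | intermediate
11 | 4'-oxomacrophorin A, (1R,6S)-1-albicanyl-4-(hydroxymethyl)-7-oxabicyclo[4.1.0]hept-3-ene-2,5-dione | C=C1CC[C@H]2C(C)(C)CCC[C@]2(C)[C@H]1C[C@@]12O[C@@H]1C(=O)C(CO)=CC2=O | intermediate
12 | 3-hydroxy-3-methylglutaric anhydride | CC1(O)CC(=O)OC(=O)C1 | starting material
13 | 4'-oxomacrophorin D | C=C1CC[C@H]2C(C)(C)CCC[C@]2(C)[C@H]1C[C@@]12O[C@@H]1C(=O)C(COC(=O)C[C@@](C)(O)CC(=O)O)=CC2=O | target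

**Step count and risks**

Total step count: 9. Longest linear sequence: 8 (steps 1 to 4 and 6 to 9, from 1).

The three steps most likely to fail, each with one fallback:

First, step 9, the new desymmetrising acylation. The catalyst may fail to tell OH from CH3 at a quaternary prochiral carbon, the free acid of the product may silence the quinuclidine, and the epoxy-enedione is sensitive to amines. The fallback is known chemistry and sets out from 11. The stereocentre is no longer induced but sorted afterwards: 11 is opened onto 12 without chiral control (DMAP 0.2 equiv, pyridine/CH2Cl2, 0 °C, the usual way hydroxymethylglutarate half-esters are made). This gives 13 together with (3'R)-4'-oxomacrophorin D F6 in about equal amounts. The two diastereomers are parted by semi-preparative HPLC, and the route is rejoined at 13.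

Second, step 6, the Negishi coupling on the quinone monoketal. The free OH of 7 may protonate 8, traces of Zn may reduce 7 back to a phenol, and β-hydride elimination at C9 would give a conjugated diene. The fallback sets out from 5 (as 8) and 6 and changes the order of events: couple at the aromatic level, dearomatise afterwards. 6 is silylated (t-BuMe2SiCl, imidazole, DMF) to the bis(tert-butyldimethylsilyl) ether of (4-bromo-3-hydroxyphenyl)methanol F1. 8 is coupled with it (Pd(OAc)2/SPhos, THF, 50 °C) to the bis(tert-butyldimethylsilyl) ether of 2-albicanyl-5-(hydroxymethyl)phenol F2. n-Bu4NF/AcOH in THF frees 2-albicanyl-5-(hydroxymethyl)phenol F3. PhI(OAc)2 (2.2 equiv) in MeOH at 0 °C then turns the phenol into the monoketal, and the route is rejoined at 9.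

Third, step 7, the directed epoxidation. The bulky albicanyl group on C2 may slow attack at C3, and the level or sense of face selection with this α-substituent is not assured. The fallback sets out from 9 and replaces reagent control by auxiliary control. Transketalisation of 9 with (2R,4R)-pentane-2,4-diol (PPTS, benzene, 4 Å MS, 50 °C) gives the (2R,4R)-pentane-2,4-diyl spiroketal analogue of 9 F4. Ph3COOH/KN(SiMe3)2 in THF at −35 °C epoxidises the same C2=C3 bond anti to the axial methyl of the dioxane chair, giving the (1R,6S)-epoxide of that spiroketal F5. TsOH·H2O in wet acetone (as in step 8, longer time) removes the diol, and the route is rejoined at 11, bypassing 10.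

**Further compounds**

F1 | step 6 | bis(tert-butyldimethylsilyl) ether of (4-bromo-3-hydroxyphenyl)methanol | CC(C)(C)[Si](C)(C)OCc1ccc(Br)c(O[Si](C)(C)C(C)(C)C)c1
F2 | step 6 | bis(tert-butyldimethylsilyl) ether of 2-albicanyl-5-(hydroxymethyl)phenol | C=C1CC[C@H]2C(C)(C)CCC[C@]2(C)[C@H]1Cc1ccc(CO[Si](C)(C)C(C)(C)C)cc1O[Si](C)(C)C(C)(C)C
F3 | step 6 | 2-albicanyl-5-(hydroxymethyl)phenol | C=C1CC[C@H]2C(C)(C)CCC[C@]2(C)[C@H]1Cc1ccc(CO)cc1O
F4 | step 7 | (2R,4R)-pentane-2,4-diyl spiroketal analogue of 9, (2R,4R)-8-albicanyl-11-(hydroxymethyl)-2,4-dimethyl-1,5-dioxaspiro[5.5]undeca-7,10-dien-9-one | C=C1CC[C@H]2C(C)(C)CCC[C@]2(C)[C@H]1CC1=CC2(O[C@H](C)C[C@@H](C)O2)C(CO)=CC1=O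
F5 | step 7 | (1R,6S)-epoxide of that spiroketal | C=C1CC[C@H]2C(C)(C)CCC[C@]2(C)[C@H]1C[C@@]12O[C@@H]1C1(O[C@H](C)C[C@@H](C)O1)C(CO)=CC2=O
F6 | step 9 | (3'R)-4'-oxomacrophorin D (C3' epimer of 13) | C=C1CC[C@H]2C(C)(C)CCC[C@]2(C)[C@H]1C[C@@]12O[C@@H]1C(=O)C(COC(=O)C[C@](C)(O)CC(=O)O)=CC2=O
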